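**Plan**

- Retrosynthesis: the five O–benzyl bonds are cut last. Ring C is then opened at C4–C4a and O1–C2, which leaves a ring A resorcinol and an α-benzyloxy aroylacetate. The CH2 bridge is cut at its bond to ring A (aryllithium plus ring D aldehyde), and ring D is traced back to 2-methylphloroglucinol by removing its formyl, O-methyl and acyl groups.
- Enabling feature: all six carbons of ring D are substituted, so it has no aromatic C–H. In the ring A precursor the bridge carbon (later C8) lies between two free hydroxyls, with the benzylated O5 para to it. The two ring A C–H carbons are therefore mirror images, and only the 8-substituted 5-benzyloxy-7-hydroxyflavone can form.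
- Forward order: ring D is built up (acylation with the ring E chain, O-methylation, formylation, benzylation), joined to lithiated ring A and deoxygenated to the diarylmethane. Ring C is then fused on thermally, and hydrogenolysis ends the route.
- Stereochemistry: the target has no stereocentre. The carbinol carbon of step 7 and the α-carbon of the keto ester are racemic and become a CH2 group and an sp2 carbon.

Key step: step 10

Remark: rings are lettered A (benzo ring of the chromenone), B (4-methoxyphenyl), C (pyranone), D (hexasubstituted benzyl ring) and E (4-hydroxyphenyl of the propanoyl chain). Phloroglucinol is used in anhydrous form.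

Step 1
Reactants: 1 phloroglucinol (benzene-1,3,5-triol)
Product: 2 3,5-bis(methoxymethoxy)phenol
Conditions: MOMCl (2.0 equiv), i-Pr2NEt (2.2 equiv), DMF, 0 °C to rt
Reagents that add atoms: chloromethyl methyl ether, COCCl
Why: Williamson-type O-alkylation (MOM protection) of a threefold-symmetric triol with two equivalents of a hard alkylating agent should give the bis-ether as the main member of a statistical mixture, from which the mono- and tris-ethers are separable by chromatography and recyclable.

Step 2
Reactants: 2 3,5-bis(methoxymethoxy)phenol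
Product: 3 1-(benzyloxy)-3,5-bis(methoxymethoxy)benzene
Conditions: BnBr, K2CO3, DMF, rt
Reagents that add atoms: benzyl bromide, BrCc1ccccc1
Why: Williamson etherification of the one remaining phenol with benzyl bromide under mild carbonate conditions that leave the acetal-type MOM ethers untouched.

Step 3
Reactants: 4 2-methylbenzene-1,3,5-triol; 5 3-(4-hydroxyphenyl)propanoic acid
Product: 6 3-(4-hydroxyphenyl)-1-(2,4,6-trihydroxy-3-methylphenyl)propan-1-one
Conditions: BF3·OEt2 (excess), 85 °C; then aq NaOAc
Reagents that add atoms: none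
Why: BF3-mediated Friedel–Crafts acylation of a phloroglucinol by a free carboxylic acid, in which the two open positions of 4 are equivalent, so that a single ketone should result and the first acyl group deactivates the ring against a second.

Step 4
Reactants: 6 3-(4-hydroxyphenyl)-1-(2,4,6-trihydroxy-3-methylphenyl)propan-1-one
Product: 7 1-(2,6-dihydroxy-4-methoxy-3-methylphenyl)-3-(4-hydroxyphenyl)propan-1-one
Conditions: Me2SO4 (1.0 equiv), K2CO3 (1.0 equiv), acetone, rt
Reagents that add atoms: dimethyl sulfate, COS(=O)(=O)OC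
Why: Regioselective Williamson O-methylation: the hydroxyl para to the ketone is the most acidic phenol of 6 and the only ring D hydroxyl not tied up in a hydrogen bond to the carbonyl, so one equivalent of carbonate should deliver mainly its phenoxide while the less acidic ring E phenol stays protonated.

Step 5
Reactants: 7 1-(2,6-dihydroxy-4-methoxy-3-methylphenyl)-3-(4-hydroxyphenyl)propan-1-one
Product: 9 2,4-dihydroxy-3-[3-(4-hydroxyphenyl)propanoyl]-6-methoxy-5-methylbenzaldehyde, via ring D dimethyliminium chloride 8 (not isolated)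
Conditions: POCl3 (1.5 equiv), DMF, EtOAc, 0 °C to rt; then H2O, 50 °C
Reagents that add atoms: N,N-dimethylformamide, CN(C)C=O; water, O
Why: Vilsmeier–Haack formylation at the only unsubstituted carbon of ring D, which is activated by an ortho hydroxyl, an ortho methoxy and a para hydroxyl group, whereas the mono-oxygenated ring E is too electron-poor to react with the chloroiminium ion at room temperature; mild hydrolysis frees the aldehyde.

Step 6
Reactants: 9 2,4-dihydroxy-3-[3-(4-hydroxyphenyl)propanoyl]-6-methoxy-5-methylbenzaldehyde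
Product: 10 2,4-bis(benzyloxy)-3-{3-[4-(benzyloxy)phenyl]propanoyl}-6-methoxy-5-methylbenzaldehyde
Conditions: BnBr (4 equiv), K2CO3 (5 equiv), n-Bu4NI (cat.), DMF, 60 °C
Reagents that add atoms: benzyl bromide, BrCc1ccccc1
Why: Exhaustive Williamson benzylation in hot DMF, which breaks the hydrogen bonds of the two carbonyl-flanked phenols; ring D has no free nuclear position left, so C-benzylation is not an option.

Step 7
Reactants: 3 1-(benzyloxy)-3,5-bis(methoxymethoxy)benzene; 10 2,4-bis(benzyloxy)-3-{3-[4-(benzyloxy)phenyl]propanoyl}-6-methoxy-5-methylbenzaldehyde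
Product: 12 racemic 1-[2,6-bis(benzyloxy)-3-{[4-(benzyloxy)-2,6-bis(methoxymethoxy)phenyl](hydroxy)methyl}-4-methoxy-5-methylphenyl]-3-[4-(benzyloxy)phenyl]propan-1-one, via ring A aryllithium 11 (not isolated)
Conditions: 3 (1.3 equiv), n-BuLi (1.25 equiv), THF, 0 °C; then 10 (1.0 equiv), −78 to −40 °C; aq NH4Cl
Reagents that add atoms: none
Why: Directed ortho-metalation at the carbon between the two cooperating MOM ethers followed by 1,2-addition of the aryllithium to the aldehyde, which is far more electrophilic than the ketone shielded by two ortho benzyloxy groups; the carbinol stereocentre forms racemic and is erased in step 8.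

Step 8
Reactants: 12 racemic diaryl carbinol
Product: 14 5-(benzyloxy)-2-[(2,4-bis(benzyloxy)-3-{3-[4-(benzyloxy)phenyl]propanoyl}-6-methoxy-5-methylphenyl)methyl]benzene-1,3-diol, via bis-MOM diarylmethane 13 (not isolated)
Conditions: Et3SiH (3 equiv), TFA (3 equiv), CH2Cl2, −20 °C; volatiles removed; then HCl (cat.), MeOH–THF, 40 °C
Reagents that add atoms: none
Why: Ionic (Kursanov–Parnes) deoxygenation: the carbinol ionises under mild acid to a benzhydryl cation stabilised by four ortho and two para oxygens and is trapped by hydride from the silane, the twisted ketone being far less prone to ionise, and subsequent acid methanolysis removes the two acetal-type MOM ethers while benzyl and methyl ethers are inert.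

Step 9
Reactants: 15 ethyl 2-(benzyloxy)acetate; 16 4-methoxybenzoyl chloride
Product: 18 racemic ethyl 2-(benzyloxy)-3-(4-methoxyphenyl)-3-oxopropanoate, via lithium ester enolate 17 (not isolated)
Conditions: 15 (2 equiv), LiHMDS (2 equiv), THF, −78 °C; then 16 (1 equiv), −78 to 0 °C; AcOH quench
Reagents that add atoms: none
Why: Crossed Claisen-type C-acylation of a preformed ester lithium enolate by an acid chloride, the second equivalent of enolate deprotonating the more acidic keto ester so that double acylation is avoided; the new stereocentre is racemic and vanishes in step 10.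

Step 10
Reactants: 14 5-(benzyloxy)-2-[(ring D aryl)methyl]benzene-1,3-diol; 18 racemic ethyl 2-(benzyloxy)-3-(4-methoxyphenyl)-3-oxopropanoate
Product: 21 3,5-bis(benzyloxy)-8-[(2,4-bis(benzyloxy)-3-{3-[4-(benzyloxy)phenyl]propanoyl}-6-methoxy-5-methylphenyl)methyl]-7-hydroxy-2-(4-methoxyphenyl)-4H-chromen-4-one, via aroylketene 19 (not isolated), via ring A 1,3-diketone 20 (not isolated)
Conditions: 18 (2.5 equiv), neat melt, Ar stream, 230–240 °C (microwave), 20 min
Reagents that add atoms: none
Why: This is a Mentzer-type thermal pyranone annulation: above about 200 °C keto ester 18 expels ethanol to give aroylketene 19, which acylates ring A of 14 at one of its two equivalent C–H carbons (ortho to a free hydroxyl, ortho to the benzyloxy group, para to the other hydroxyl), while O-acyl adducts revert to the ketene at this temperature, so that C4–C4a is formed as diketone 20. The hydroxyl next to the new acyl group then adds to the anisoyl carbonyl (6-exo-trig hemiketal) and loss of water gives the aromatic pyranone, which forms O1–C2 and closes ring C with the benzyloxy group already on C3. The closest known reaction is the uncatalysed melt condensation of phloroglucinol-type phenols with alkyl aroylacetates, 2-substituted ones included, to 5,7-dioxygenated flavones. No stereocentre is created, and the racemic α-carbon of 18 becomes the sp2 carbon C3. The step needs the bridge to end up on C8: the mirror plane of 14 through the CH2-bearing carbon and the benzyloxy-bearing carbon makes both acylation sites identical, the benzylated O5 cannot close a ring, and neither ring D (no aromatic C–H) nor the mono-oxygenated ring E is acylated. Chromone rather than coumarin formation should follow from the acid-free conditions and from the α-benzyloxy group, which disfavours arene attack on the ketone carbonyl, and a second annulation at C6 is held back because the new pyranone carbonyl deactivates ring A.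

Step 11
Reactants: 21 penta-O-benzyl flavone
Product: 22 4'''-hydroxytrianguletin
Conditions: H2 (1 atm), 10% Pd/C, THF–MeOH, rt
Reagents that add atoms: none
Why: Heterogeneous catalytic hydrogenolysis of the five benzylic C–O bonds; under one atmosphere of hydrogen the pyranone double bond, the hindered hydrogen-bonded aryl ketone, the diarylmethane bridge and the two methyl ethers are expected to remain intact.

**Compound list**

1 | phloroglucinol (benzene-1,3,5-triol) | Oc1cc(O)cc(O)c1 | starting material
2 | 3,5-bis(methoxymethoxy)phenol | COCOc1cc(O)cc(OCOC)c1 | intermediate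
3 | 1-(benzyloxy)-3,5-bis(methoxymethoxy)benzene | COCOc1cc(OCc2ccccc2)cc(OCOC)c1 | intermediate
4 | 2-methylbenzene-1,3,5-triol | Cc1c(O)cc(O)cc1O | starting material
5 | 3-(4-hydroxyphenyl)propanoic acid | OC(=O)CCc1ccc(O)cc1 | starting material
6 | 3-(4-hydroxyphenyl)-1-(2,4,6-trihydroxy-3-methylphenyl)propan-1-one | Cc1c(O)cc(O)c(C(=O)CCc2ccc(O)cc2)c1O | intermediate
7 | 1-(2,6-dihydroxy-4-methoxy-3-methylphenyl)-3-(4-hydroxyphenyl)propan-1-one | COc1cc(O)c(C(=O)CCc2ccc(O)cc2)c(O)c1C | intermediate
8 | {2,4-dihydroxy-3-[3-(4-hydroxyphenyl)propanoyl]-6-methoxy-5-methylphenyl}methylidene(dimethyl)iminium chloride | C[N+](C)=Cc1c(O)c(C(=O)CCc2ccc(O)cc2)c(O)c(C)c1OC.[Cl-] | intermediate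
9 | 2,4-dihydroxy-3-[3-(4-hydroxyphenyl)propanoyl]-6-methoxy-5-methylbenzaldehyde | O=Cc1c(O)c(C(=O)CCc2ccc(O)cc2)c(O)c(C)c1OC | intermediate
10 | 2,4-bis(benzyloxy)-3-{3-[4-(benzyloxy)phenyl]propanoyl}-6-methoxy-5-methylbenzaldehyde | O=Cc1c(OCc2ccccc2)c(C(=O)CCc2ccc(OCc3ccccc3)cc2)c(OCc2ccccc2)c(C)c1OC | intermediate
11 | [4-(benzyloxy)-2,6-bis(methoxymethoxy)phenyl]lithium | [Li]c1c(OCOC)cc(OCc2ccccc2)cc1OCOC | intermediate
12 | racemic 1-[2,6-bis(benzyloxy)-3-{[4-(benzyloxy)-2,6-bis(methoxymethoxy)phenyl](hydroxy)methyl}-4-methoxy-5-methylphenyl]-3-[4-(benzyloxy)phenyl]propan-1-one | OC(c1c(OCOC)cc(OCc2ccccc2)cc1OCOC)c1c(OCc2ccccc2)c(C(=O)CCc2ccc(OCc3ccccc3)cc2)c(OCc2ccccc2)c(C)c1OC | intermediate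
13 | 1-[2,6-bis(benzyloxy)-3-{[4-(benzyloxy)-2,6-bis(methoxymethoxy)phenyl]methyl}-4-methoxy-5-methylphenyl]-3-[4-(benzyloxy)phenyl]propan-1-one | COCOc1cc(OCc2ccccc2)cc(OCOC)c1Cc1c(OCc2ccccc2)c(C(=O)CCc2ccc(OCc3ccccc3)cc2)c(OCc2ccccc2)c(C)c1OC | intermediate
14 | 5-(benzyloxy)-2-[(2,4-bis(benzyloxy)-3-{3-[4-(benzyloxy)phenyl]propanoyl}-6-methoxy-5-methylphenyl)methyl]benzene-1,3-diol | Oc1cc(OCc2ccccc2)cc(O)c1Cc1c(OCc2ccccc2)c(C(=O)CCc2ccc(OCc3ccccc3)cc2)c(OCc2ccccc2)c(C)c1OC | intermediate
15 | ethyl 2-(benzyloxy)acetate | CCOC(=O)COCc1ccccc1 | starting material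
16 | 4-methoxybenzoyl chloride | COc1ccc(cc1)C(Cl)=O | starting material
17 | lithium enolate of ethyl 2-(benzyloxy)acetate (enolate geometry not defined) | CCOC(O[Li])=COCc1ccccc1 | intermediate
18 | racemic ethyl 2-(benzyloxy)-3-(4-methoxyphenyl)-3-oxopropanoate | CCOC(=O)C(OCc1ccccc1)C(=O)c1ccc(OC)cc1 | intermediate
19 | 2-(benzyloxy)-3-(4-methoxyphenyl)-3-oxoprop-1-en-1-one (aroylketene) | O=C=C(OCc1ccccc1)C(=O)c1ccc(OC)cc1 | intermediate
20 | racemic 2-(benzyloxy)-1-{6-(benzyloxy)-2,4-dihydroxy-3-[(2,4-bis(benzyloxy)-3-{3-[4-(benzyloxy)phenyl]propanoyl}-6-methoxy-5-methylphenyl)methyl]phenyl}-3-(4-methoxyphenyl)propane-1,3-dione | COc1ccc(cc1)C(=O)C(OCc1ccccc1)C(=O)c1c(OCc2ccccc2)cc(O)c(Cc2c(OCc3ccccc3)c(C(=O)CCc3ccc(OCc4ccccc4)cc3)c(OCc3ccccc3)c(C)c2OC)c1O | intermediate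
21 | 3,5-bis(benzyloxy)-8-[(2,4-bis(benzyloxy)-3-{3-[4-(benzyloxy)phenyl]propanoyl}-6-methoxy-5-methylphenyl)methyl]-7-hydroxy-2-(4-methoxyphenyl)-4H-chromen-4-one | COc1ccc(cc1)-c1oc2c(Cc3c(OCc4ccccc4)c(C(=O)CCc4ccc(OCc5ccccc5)cc4)c(OCc4ccccc4)c(C)c3OC)c(O)cc(OCc3ccccc3)c2c(=O)c1OCc1ccccc1 | intermediate
22 | 4'''-hydroxytrianguletin, 8-({2,4-dihydroxy-3-[3-(4-hydroxyphenyl)propanoyl]-6-methoxy-5-methylphenyl}methyl)-3,5,7-trihydroxy-2-(4-methoxyphenyl)-4H-chromen-4-one | COc1ccc(-c2oc3c(Cc4c(O)c(C(=O)CCc5ccc(O)cc5)c(O)c(C)c4OC)c(O)cc(O)c3c(=O)c2O)cc1 | target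

**Step count and risks**

Total step count: 11. Longest linear sequence: 8 steps (steps 3, 4, 5, 6, 7, 8, 10, 11).

The three steps most likely to fail are these.

Step 10. At the temperature needed to release the ketene, benzyl groups may migrate or be lost. The reaction may also stall at reversible O-acylation of the two phenols without C-acylation of the crowded ring A, or the oxidation-prone resorcinol may decompose before the pyranone closes. The fallback sets out from 14 and comes back at 21, forming the same two bonds one after the other by classical chemistry. Hoesch acylation of 14 with benzyloxyacetonitrile (ZnCl2, HCl, Et2O, 0 °C) would give the ketiminium chloride F1 at one of the two equivalent ring A carbons. Warm water would hydrolyse it to the ω-benzyloxy ketone F2. Allan–Robinson condensation of F2 with 4-methoxybenzoic anhydride and potassium 4-methoxybenzoate at about 160 °C would close ring C and acylate the remaining phenol, giving the 7-O-(4-methoxybenzoyl) flavone F3. KOH in aqueous methanol would cleave that ester to 21.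

Step 7. Proton transfer from the CH2 next to the ketone (or from a benzylic OCH2) to the aryllithium, together with slow addition to the doubly ortho-substituted aldehyde, may return protonated 3 and unchanged 10. The fallback sets out from 10 and 11 and comes back at 13, replacing carbonyl addition by cross-coupling. NaBH4 in THF–MeOH at −20 °C should reduce only the aldehyde of 10 to the benzylic alcohol F4. CBr4 and PPh3 in CH2Cl2 would convert it into the benzylic bromide F5. Aryllithium 11 would be transmetalated with ZnCl2 to the arylzinc chloride F6, and Negishi coupling of F5 with F6 (Pd(PPh3)4, THF, 50 °C) would give 13 directly. The acid methanolysis stage of step 8 then leads to 14.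

Step 8. Under acid the very electron-rich carbinol may fragment by loss of ring A, an ortho MOM group may capture the benzylic centre as a cyclic acetal, the silane may begin to reduce the ketone, or the methylene bridge may be cut during the acidic MOM removal. The fallback sets out from 12 and comes back at 14, avoiding protic acid throughout. MsCl and Et3N in CH2Cl2 at −20 °C would convert 12 into the diarylmethyl chloride F7 by way of the mesylate. Radical-chain reduction with n-Bu3SnH and AIBN in toluene at 80 °C would replace chlorine by hydrogen and give 13. ZnBr2 with n-PrSH in CH2Cl2 at rt would then remove both MOM groups under aprotic conditions to give 14.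

**Further compounds**

F1 | step 10 | 2-(benzyloxy)-1-{6-(benzyloxy)-2,4-dihydroxy-3-[(2,4-bis(benzyloxy)-3-{3-[4-(benzyloxy)phenyl]propanoyl}-6-methoxy-5-methylphenyl)methyl]phenyl}ethan-1-iminium chloride | [NH2+]=C(COCc1ccccc1)c1c(OCc2ccccc2)cc(O)c(Cc2c(OCc3ccccc3)c(C(=O)CCc3ccc(OCc4ccccc4)cc3)c(OCc3ccccc3)c(C)c2OC)c1O.[Cl-]
F2 | step 10 | 2-(benzyloxy)-1-{6-(benzyloxy)-2,4-dihydroxy-3-[(2,4-bis(benzyloxy)-3-{3-[4-(benzyloxy)phenyl]propanoyl}-6-methoxy-5-methylphenyl)methyl]phenyl}ethan-1-one | O=C(COCc1ccccc1)c1c(OCc2ccccc2)cc(O)c(Cc2c(OCc3ccccc3)c(C(=O)CCc3ccc(OCc4ccccc4)cc3)c(OCc3ccccc3)c(C)c2OC)c1O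
F3 | step 10 | 3,5-bis(benzyloxy)-8-[(2,4-bis(benzyloxy)-3-{3-[4-(benzyloxy)phenyl]propanoyl}-6-methoxy-5-methylphenyl)methyl]-2-(4-methoxyphenyl)-4-oxo-4H-chromen-7-yl 4-methoxybenzoate | COc1ccc(cc1)-c1oc2c(Cc3c(OCc4ccccc4)c(C(=O)CCc4ccc(OCc5ccccc5)cc4)c(OCc4ccccc4)c(C)c3OC)c(OC(=O)c3ccc(OC)cc3)cc(OCc3ccccc3)c2c(=O)c1OCc1ccccc1
F4 | step 7 | 1-[2,6-bis(benzyloxy)-3-(hydroxymethyl)-4-methoxy-5-methylphenyl]-3-[4-(benzyloxy)phenyl]propan-1-one | OCc1c(OCc2ccccc2)c(C(=O)CCc2ccc(OCc3ccccc3)cc2)c(OCc2ccccc2)c(C)c1OC
F5 | step 7 | 1-[2,6-bis(benzyloxy)-3-(bromomethyl)-4-methoxy-5-methylphenyl]-3-[4-(benzyloxy)phenyl]propan-1-one | BrCc1c(OCc2ccccc2)c(C(=O)CCc2ccc(OCc3ccccc3)cc2)c(OCc2ccccc2)c(C)c1OC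
F6 | step 7 | [4-(benzyloxy)-2,6-bis(methoxymethoxy)phenyl]zinc chloride | Cl[Zn]c1c(OCOC)cc(OCc2ccccc2)cc1OCOC
F7 | step 8 | racemic 1-[2,6-bis(benzyloxy)-3-{[4-(benzyloxy)-2,6-bis(methoxymethoxy)phenyl](chloro)methyl}-4-methoxy-5-methylphenyl]-3-[4-(benzyloxy)phenyl]propan-1-one | ClC(c1c(OCOC)cc(OCc2ccccc2)cc1OCOC)c1c(OCc2ccccc2)c(C(=O)CCc2ccc(OCc3ccccc3)cc2)c(OCc2ccccc2)c(C)c1OC
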